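Guaiane numbering is used (C1/C5 ring fusion, C4 methyl carbon, C7 carbinol‑bearing carbon, C8 ester carbon, C10 alkene methyl carbon). The seven‑membered ring is divided into the three‑carbon unit C9–C10–C1, which already contains the tetrasubstituted C1=C10 alkene, and the four‑carbon unit C5–C6–C7–C8 with oxygen on C8; C2–C4 of the cyclopentane act as tether. A vinylcarbenoid at C1, generated with Rh2(O2CC7H15)4, cyclopropanates C5=C6 and the cis‑divinylcyclopropane rearranges (Cope), so one operation makes C1–C5 and C8–C9, both rings and the C5 and C8 stereocentres. Its precursor is an open‑chain diazoketone carrying an isopropenyl group and an alkoxydienoate, built from (S)‑but‑3‑yn‑2‑ol.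

Key step: step 10

Remark: (S)-but-3-yn-2-ol, 2-methylallylmagnesium chloride and 4-acetoxy-3-methoxycinnamic acid are taken as purchased; locants C1–C15 in the text are guaiane locants of the target.

Step 1
Reactants: 1 (S)-but-3-yn-2-ol
Product: 2 (S)-but-3-yn-2-yl 4-methylbenzenesulfonate
Conditions: TsCl, Et3N, DMAP (cat.), CH2Cl2, 0 °C to rt
Reagents that add atoms: 4-toluenesulfonyl chloride Cc1ccc(cc1)S(=O)(=O)Cl
Why: O-sulfonylation of the secondary alcohol does not touch the stereocentre (retention).

Step 2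
Reactants: 2 (S)-but-3-yn-2-yl 4-methylbenzenesulfonate; 3 dimethyl malonate
Product: 4 dimethyl 2-[(2S)-but-3-yn-2-yl]propanedioate
Conditions: NaH, DMF, 0 to 60 °C
Reagents that add atoms: none
Why: SN2 displacement of the secondary propargylic tosylate by the soft malonate anion should proceed with inversion and so fixes the future C4 methyl stereocentre (the descriptor stays S only because the priorities change).

Step 3
Reactants: 4 dimethyl 2-[(2S)-but-3-yn-2-yl]propanedioate
Product: 5 methyl (3S)-3-methylpent-4-ynoate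
Conditions: LiCl, H2O, DMSO, 150 °C
Reagents that add atoms: none
Why: Krapcho dealkoxycarbonylation removes one ester under neutral conditions without affecting the stereocentre or the terminal alkyne.

Step 4
Reactants: 6 methyl propiolate; 7 4-methoxybenzyl alcohol
Product: 8 methyl (E)-3-[(4-methoxybenzyl)oxy]prop-2-enoate
Conditions: N-methylmorpholine (10 mol %), CH2Cl2, rt
Reagents that add atoms: none
Why: Amine-catalysed oxa-Michael addition of an alcohol to a propiolate should give the (E)-3-alkoxyacrylate.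

Step 5
Reactants: 8 methyl (E)-3-[(4-methoxybenzyl)oxy]prop-2-enoate
Product: 10 methyl (Z)-2-iodo-3-[(4-methoxybenzyl)oxy]prop-2-enoate, via iodoacetoxy adduct 9 (not isolated)
Conditions: NIS, AcOH, CH2Cl2, rt; then Et3N, 0 °C
Reagents that add atoms: N-iodosuccinimide O=C1CCC(=O)N1I
Why: Iodoacetoxylation of the enol ether followed by base-induced loss of acetic acid is the usual route to (Z)-2-iodo-3-alkoxyacrylates, with iodine and the ether oxygen on the same side.

Step 6
Reactants: 5 methyl (3S)-3-methylpent-4-ynoate; 10 methyl (Z)-2-iodo-3-[(4-methoxybenzyl)oxy]prop-2-enoate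
Product: 13 dimethyl (2E,3E,5S)-2-{[(4-methoxybenzyl)oxy]methylidene}-5-methylhept-3-enedioate, via alkenylzirconocene chloride 11 (not isolated), via alkenylzinc chloride 12 (not isolated)
Conditions: Cp2Zr(H)Cl, THF, rt; ZnCl2; then 10, Pd(PPh3)4 (5 mol %), rt
Reagents that add atoms: none
Why: Syn hydrozirconation of the terminal alkyne gives the (E)-alkenyl metal, and Negishi coupling after Zr-to-Zn exchange proceeds with retention at both partners, so C5=C6 is E and the C8 oxygen lies cis to C6.

Step 7
Reactants: 13 dimethyl (2E,3E,5S)-2-{[(4-methoxybenzyl)oxy]methylidene}-5-methylhept-3-enedioate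
Product: 14 methyl (2E,3E,5S)-7-[methoxy(methyl)amino]-2-{[(4-methoxybenzyl)oxy]methylidene}-5-methyl-7-oxohept-3-enoate
Conditions: MeNH(OMe)·HCl, iPrMgCl, THF, −20 °C
Reagents that add atoms: N,O-dimethylhydroxylamine hydrochloride CNOC.Cl
Why: The magnesium amide should convert only the saturated ester into the Weinreb amide, because the alkoxyacrylate ester is a far less electrophilic vinylogous carbonate.

Step 8
Reactants: 14 Weinreb amide; 15 2-methylallylmagnesium chloride
Product: 16 methyl (2E,3E,5S)-2-{[(4-methoxybenzyl)oxy]methylidene}-5,9-dimethyl-7-oxodeca-3,9-dienoate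
Conditions: THF, −78 °C; AcOH quench at −78 °C
Reagents that add atoms: none
Why: Grignard addition to a Weinreb amide stops at the chelated tetrahedral intermediate, and the cold acidic quench should release the β,γ-unsaturated ketone without conjugation.

Step 9
Reactants: 16 β,γ-unsaturated ketone
Product: 17 methyl (2E,3E,5S)-8-diazo-2-{[(4-methoxybenzyl)oxy]methylidene}-5,9-dimethyl-7-oxodeca-3,9-dienoate
Conditions: p-ABSA, DBU, MeCN, 0 °C; used at once
Reagents that add atoms: 4-acetamidobenzenesulfonyl azide CC(=O)Nc1ccc(cc1)S(=O)(=O)N=[N+]=[N-]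
Why: Regitz diazo transfer should take place at the methylene activated by both the carbonyl and the isopropenyl group, giving the vinyl diazo ketone.

Step 10
Reactants: 17 vinyl diazo ketone
Product: 19 methyl (3S,3aR,6S)-6-[(4-methoxybenzyl)oxy]-3,8-dimethyl-1-oxo-1,2,3,3a,6,7-hexahydroazulene-5-carboxylate, via cis-divinylcyclopropane 18 (not isolated)
Conditions: Rh2(O2CC7H15)4 (1 mol %), toluene, slow addition at 25 °C; then 110 °C
Reagents that add atoms: none
Why: Rh2(O2CC7H15)4 expels N2 from 17 to give a vinylcarbenoid at C1, which adds to the tethered C5=C6 bond to form the cis-divinylcyclopropane 18 (bonds C1–C5 and C1–C6), and on heating 18 undergoes a [3,3] (Cope) shift that forms C8–C9, breaks C1–C6 and leaves the alkenes at C1=C10 and C6=C7. The closest known reaction type is the tandem intramolecular cyclopropanation/divinylcyclopropane rearrangement of dienes tethered to vinyl diazo carbonyl compounds, an extension of the diazoketone–diene cyclopropanation that gives vinylcyclopropanes. The five-membered ring closes in the [2+1] step by 5-exo attack of C1 on C5 (a bicyclo[3.1.0]hexan-2-one), and the seven-membered ring closes by the concerted boat-type sigmatropic ring expansion of the cyclopropane. C8 follows stereospecifically from alkene geometry: the (E)-C5=C6 bond places the C6 vinyl group cis to the isopropenyl group, and in the boat transition state the C8 oxygen, which is cis to C6 on C7=C8, ends up cis to H5. C5 is set against the C4 methyl stereocentre, which is expected to sit pseudo-equatorially on the cyclopropane side of the boat-like bicyclo[3.1.0]hexanone transition state and so trans to H5; because C4 is retained, any C5,C8-diastereomer is a separable by-product and not a loss of enantiopurity. The step needs attack at C5=C6 and not at the push-pull C7=C8 bond, which the three-atom tether and the ester on C7 secure, and it needs freedom from 1,2-hydride shift, which the C2 carbonyl and the fully substituted C10 secure.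

Step 11
Reactants: 19 bicyclic keto ester
Product: 20 methyl (3S,3aR,6S)-1-hydroxy-6-[(4-methoxybenzyl)oxy]-3,8-dimethyl-1,2,3,3a,6,7-hexahydroazulene-5-carboxylate (both C2 carbinol epimers)
Conditions: NaBH4, CeCl3·7H2O, MeOH, −78 to −40 °C
Reagents that add atoms: none
Why: Luche 1,2-reduction of the cyclopentenone leaves the enoate untouched, and the configuration of the new carbinol does not matter because the oxygen is removed in the next step.

Step 12
Reactants: 20 allylic alcohol
Product: 21 methyl (3S,3aR,6S)-6-[(4-methoxybenzyl)oxy]-3,8-dimethyl-1,2,3,3a,6,7-hexahydroazulene-5-carboxylate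
Conditions: Et3SiH, BF3·OEt2, CH2Cl2, −78 °C
Reagents that add atoms: none
Why: Ionisation gives an allyl cation that should take hydride from the silane at the less hindered secondary C2 terminus, which keeps the tetrasubstituted C1=C10 alkene (ionic deoxygenation).

Step 13
Reactants: 21 PMB ether
Product: 22 methyl (3S,3aR,6S)-6-hydroxy-3,8-dimethyl-1,2,3,3a,6,7-hexahydroazulene-5-carboxylate
Conditions: DDQ, CH2Cl2/pH 7 buffer, 0 °C
Reagents that add atoms: none
Why: Oxidative cleavage of the 4-methoxybenzyl ether by DDQ should free the C8 hydroxyl without touching ester or alkenes.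

Step 14
Reactants: 22 hydroxy enoate
Product: 23 methyl (3S,3aS,5S,6S)-6-hydroxy-3,8-dimethyl-1,2,3,3a,4,5,6,7-octahydroazulene-5-carboxylate
Conditions: H2 (40 bar), [Rh(nbd)(dppb)]BF4 (5 mol %), CH2Cl2, rt
Reagents that add atoms: none
Why: Hydroxyl-directed hydrogenation of the α-(hydroxyalkyl)acrylate unit should deliver hydrogen to C6=C7 from the face of the C8 hydroxyl, making H7 cis to O8 (ester trans to OH), while the tetrasubstituted C1=C10 alkene is inert to this catalyst.

Step 15
Reactants: 23 hydroxy ester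
Product: 24 (3S,3aS,5S,6S)-5-(2-hydroxypropan-2-yl)-3,8-dimethyl-1,2,3,3a,4,5,6,7-octahydroazulen-6-ol
Conditions: MeMgBr (5 equiv), THF, 0 °C to rt
Reagents that add atoms: methylmagnesium bromide C[Mg]Br
Why: Double Grignard addition to the ester gives the tertiary carbinol at C11, the C8 magnesium alkoxide formed first keeping the β-hydroxy ester from eliminating.

Step 16
Reactants: 24 diol; 25 4-acetoxy-3-methoxycinnamic acid
Product: 26 (3S,3aS,5S,6S)-5-(2-hydroxypropan-2-yl)-3,8-dimethyl-1,2,3,3a,4,5,6,7-octahydroazulen-6-yl (E)-3-(4-acetoxy-3-methoxyphenyl)prop-2-enoate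
Conditions: EDC·HCl, DMAP, CH2Cl2, rt
Reagents that add atoms: none
Why: Steglich acylation should occur only at the secondary C8 hydroxyl, the tertiary alcohol being unreactive, and it retains the C8 configuration.

Step 17
Reactants: 26 acetyl-protected ester
Product: 27 the target, (3S,3aS,5S,6S)-5-(2-hydroxypropan-2-yl)-3,8-dimethyl-1,2,3,3a,4,5,6,7-octahydroazulen-6-yl (E)-3-(4-hydroxy-3-methoxyphenyl)prop-2-enoate
Conditions: pyrrolidine, CH2Cl2, 0 °C
Reagents that add atoms: none
Why: Aminolysis cleaves the aryl acetate much faster than the alkyl cinnamate and so should release the phenol without touching the C8 ester.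

Compound list
1 | (S)-but-3-yn-2-ol | C#C[C@H](C)O | starting material
2 | (S)-but-3-yn-2-yl 4-methylbenzenesulfonate | C#C[C@H](C)OS(=O)(=O)c1ccc(C)cc1 | intermediate
3 | dimethyl malonate | COC(=O)CC(=O)OC | starting material
4 | dimethyl 2-[(2S)-but-3-yn-2-yl]propanedioate | C#C[C@@H](C)C(C(=O)OC)C(=O)OC | intermediate
5 | methyl (3S)-3-methylpent-4-ynoate | C#C[C@@H](C)CC(=O)OC | intermediate
6 | methyl propiolate | C#CC(=O)OC | starting material
7 | 4-methoxybenzyl alcohol | COc1ccc(CO)cc1 | starting material
8 | methyl (E)-3-[(4-methoxybenzyl)oxy]prop-2-enoate | COC(=O)/C=C/OCc1ccc(OC)cc1 | intermediate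
9 | methyl 3-acetoxy-2-iodo-3-[(4-methoxybenzyl)oxy]propanoate (iodoacetoxy adduct, diastereomer mixture, not isolated) | COC(=O)C(I)C(OC(C)=O)OCc1ccc(OC)cc1 | intermediate
10 | methyl (Z)-2-iodo-3-[(4-methoxybenzyl)oxy]prop-2-enoate | COC(=O)/C(I)=C/OCc1ccc(OC)cc1 | intermediate
11 | (E)-alkenylzirconocene chloride from 5, Cp2Zr(Cl)–CH=CH–CH(CH3)CH2CO2CH3 with (3S) centre (not isolated) | COC(=O)C[C@H](C)/C=C/[Zr](Cl)(C1C=CC=C1)C1C=CC=C1 | intermediate
12 | (E)-alkenylzinc chloride, ClZn–CH=CH–CH(CH3)CH2CO2CH3 with (3S) centre (not isolated) | COC(=O)C[C@H](C)/C=C/[Zn]Cl | intermediate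
13 | dimethyl (2E,3E,5S)-2-{[(4-methoxybenzyl)oxy]methylidene}-5-methylhept-3-enedioate | COC(=O)C[C@H](C)/C=C/C(C(=O)OC)=C\OCc1ccc(OC)cc1 | intermediate
14 | methyl (2E,3E,5S)-7-[methoxy(methyl)amino]-2-{[(4-methoxybenzyl)oxy]methylidene}-5-methyl-7-oxohept-3-enoate | CON(C)C(=O)C[C@H](C)/C=C/C(C(=O)OC)=C\OCc1ccc(OC)cc1 | intermediate
15 | 2-methylallylmagnesium chloride | CC(=C)C[Mg]Cl | starting material
16 | methyl (2E,3E,5S)-2-{[(4-methoxybenzyl)oxy]methylidene}-5,9-dimethyl-7-oxodeca-3,9-dienoate | CC(=C)CC(=O)C[C@H](C)/C=C/C(C(=O)OC)=C\OCc1ccc(OC)cc1 | intermediate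
17 | methyl (2E,3E,5S)-8-diazo-2-{[(4-methoxybenzyl)oxy]methylidene}-5,9-dimethyl-7-oxodeca-3,9-dienoate | CC(=C)C(=[N+]=[N-])C(=O)C[C@H](C)/C=C/C(C(=O)OC)=C\OCc1ccc(OC)cc1 | intermediate
18 | 1-isopropenyl-4-methylbicyclo[3.1.0]hexan-2-one carrying on C6, cis to the isopropenyl group, the (E)-1-(methoxycarbonyl)-2-[(4-methoxybenzyl)oxy]vinyl group; 4-methyl on the cyclopropane side (not isolated) | O=C1C[C@H](C)[C@@H]2[C@@H](/C(C(=O)OC)=C\OCc3ccc(OC)cc3)[C@]12C(C)=C | intermediate
19 | methyl (3S,3aR,6S)-6-[(4-methoxybenzyl)oxy]-3,8-dimethyl-1-oxo-1,2,3,3a,6,7-hexahydroazulene-5-carboxylate (C4 methyl trans to H5, H5 cis to O8) | COc1ccc(CO[C@H]2CC(C)=C3C(=O)C[C@H](C)[C@@H]3C=C2C(=O)OC)cc1 | intermediate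
20 | methyl (3S,3aR,6S)-1-hydroxy-6-[(4-methoxybenzyl)oxy]-3,8-dimethyl-1,2,3,3a,6,7-hexahydroazulene-5-carboxylate (carbinol epimers) | COc1ccc(CO[C@H]2CC(C)=C3C(O)C[C@H](C)[C@@H]3C=C2C(=O)OC)cc1 | intermediate
21 | methyl (3S,3aR,6S)-6-[(4-methoxybenzyl)oxy]-3,8-dimethyl-1,2,3,3a,6,7-hexahydroazulene-5-carboxylate | COc1ccc(CO[C@H]2CC(C)=C3CC[C@H](C)[C@@H]3C=C2C(=O)OC)cc1 | intermediate
22 | methyl (3S,3aR,6S)-6-hydroxy-3,8-dimethyl-1,2,3,3a,6,7-hexahydroazulene-5-carboxylate | O[C@H]1CC(C)=C2CC[C@H](C)[C@@H]2C=C1C(=O)OC | intermediate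
23 | methyl (3S,3aS,5S,6S)-6-hydroxy-3,8-dimethyl-1,2,3,3a,4,5,6,7-octahydroazulene-5-carboxylate | O[C@H]1CC(C)=C2CC[C@H](C)[C@@H]2C[C@@H]1C(=O)OC | intermediate
24 | (3S,3aS,5S,6S)-5-(2-hydroxypropan-2-yl)-3,8-dimethyl-1,2,3,3a,4,5,6,7-octahydroazulen-6-ol | O[C@H]1CC(C)=C2CC[C@H](C)[C@@H]2C[C@@H]1C(C)(C)O | intermediate
25 | 4-acetoxy-3-methoxycinnamic acid (O-acetylferulic acid) | CC(=O)Oc1ccc(/C=C/C(=O)O)cc1OC | starting material
26 | (3S,3aS,5S,6S)-5-(2-hydroxypropan-2-yl)-3,8-dimethyl-1,2,3,3a,4,5,6,7-octahydroazulen-6-yl (E)-3-(4-acetoxy-3-methoxyphenyl)prop-2-enoate | CC(=O)Oc1ccc(/C=C/C(=O)O[C@H]2CC(C)=C3CC[C@H](C)[C@@H]3C[C@@H]2C(C)(C)O)cc1OC | intermediate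
27 | (3S,3aS,5S,6S)-5-(2-hydroxypropan-2-yl)-3,8-dimethyl-1,2,3,3a,4,5,6,7-octahydroazulen-6-yl (E)-3-(4-hydroxy-3-methoxyphenyl)prop-2-enoate | COc1cc(/C=C/C(=O)O[C@H]2CC(C)=C3CC[C@H](C)[C@@H]3C[C@@H]2C(C)(C)O)ccc1O | target

Total step count: 17.
Longest linear sequence: 15 steps (steps 1–3 and 6–17, from 1); steps 4 and 5 form the short branch to iodide 10.

Steps most likely to fail

Step 10 (key step). The C4 methyl group may discriminate only weakly between the two faces of C5=C6, or may even favour the other face, which would leave the wanted (3S,3aR,6S) isomer as the minor, though separable, product. The vinyl diazo ketone may also be lost before metal capture by 1,5-electrocyclisation or carbenoid dimerisation. The fallback makes the same two bonds without a diazo compound, by a Lewis-acid-mediated (4+3) cycloaddition of an allyl cation. It sets out from 13 and comes back at 21. The saturated ester of 13 is reduced selectively with LiBH4 to methyl (2E,3E,5S)-7-hydroxy-2-{[(4-methoxybenzyl)oxy]methylidene}-5-methylhept-3-enoate F1, and I2/PPh3/imidazole converts this into the primary iodide F2. The known reagent PhSO2CH2C(=CH2)CH2SiMe3 is lithiated with n-BuLi in THF/HMPA at −78 °C and alkylated with F2 to give the allylic sulfone F3. TiCl4 in CH2Cl2 at −78 °C should ionise the sulfone to a 2-(silylmethyl)allyl cation, which adds across C5 and C8 of the diene and loses the silyl group to give the exo-methylene cycloadduct F4 (C10=CH2, H at C1). TsOH in benzene should then move the exocyclic double bond into the tetrasubstituted C1=C10 position, which gives 21. The different transition state (no metal carbene, Lewis acid and temperature as variables) offers a second chance for face selection, and the diastereomers remain separable.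

Step 12. The allyl cation may lose a proton to give dienes, may be captured by hydride at C10, or may be trapped by the ether oxygen on C8. The fallback replaces the cation by an allyl radical; it sets out from 20 and comes back at 21. Alcohol 20 is converted with PhOC(S)Cl, pyridine and DMAP into the O-phenyl thionocarbonate F5, and Bu3SnH/AIBN in toluene at 80 °C (Barton–McCombie deoxygenation) should deliver hydrogen to the less substituted C2 terminus of the allyl radical, giving 21; a prior [3,3] shift of the thionocarbonate would lead to the same radical.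

Step 9. Diazo transfer to a methylene activated by only one carbonyl may be slow, and the base may move the β,γ-double bond into conjugation or the azide may add elsewhere. The fallback builds the diazo ketone first and the isopropenyl group afterwards; it sets out from 14 and comes back at 17. MeMgBr converts 14 into the methyl ketone F6; LiHMDS and CF3CO2CH2CF3 give the trifluoroacetyl ketone F7 (not isolated), which with MsN3 and Et3N undergoes detrifluoroacetylative diazo transfer to the diazomethyl ketone F8. Deprotonation of F8 with LDA at −78 °C and addition to acetone gives the tertiary β-hydroxy diazo ketone F9, and dehydration with POCl3/Et3N, which can only take place towards a methyl group, gives 17.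

Further compounds
F1 | step 10 | methyl (2E,3E,5S)-7-hydroxy-2-{[(4-methoxybenzyl)oxy]methylidene}-5-methylhept-3-enoate | OCC[C@H](C)/C=C/C(C(=O)OC)=C\OCc1ccc(OC)cc1
F2 | step 10 | methyl (2E,3E,5S)-7-iodo-2-{[(4-methoxybenzyl)oxy]methylidene}-5-methylhept-3-enoate | ICC[C@H](C)/C=C/C(C(=O)OC)=C\OCc1ccc(OC)cc1
F3 | step 10 | methyl (2E,3E,5S)-2-{[(4-methoxybenzyl)oxy]methylidene}-5-methyl-8-(phenylsulfonyl)-9-[(trimethylsilyl)methyl]deca-3,9-dienoate (sulfone carbon epimers) | C=C(C[Si](C)(C)C)C(CC[C@H](C)/C=C/C(C(=O)OC)=C\OCc1ccc(OC)cc1)S(=O)(=O)c1ccccc1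
F4 | step 10 | exo-methylene isomer of 21 (C10=CH2, H at C1, C1 epimers) | COc1ccc(CO[C@H]2CC(=C)C3CC[C@H](C)[C@@H]3C=C2C(=O)OC)cc1
F5 | step 12 | O-phenyl thionocarbonate of 20 | COc1ccc(CO[C@H]2CC(C)=C3C(OC(=S)Oc4ccccc4)C[C@H](C)[C@@H]3C=C2C(=O)OC)cc1
F6 | step 9 | methyl (2E,3E,5S)-2-{[(4-methoxybenzyl)oxy]methylidene}-5-methyl-7-oxooct-3-enoate | CC(=O)C[C@H](C)/C=C/C(C(=O)OC)=C\OCc1ccc(OC)cc1
F7 | step 9 | methyl (2E,3E,5S)-10,10,10-trifluoro-2-{[(4-methoxybenzyl)oxy]methylidene}-5-methyl-7,9-dioxodec-3-enoate (not isolated) | O=C(CC(=O)C[C@H](C)/C=C/C(C(=O)OC)=C\OCc1ccc(OC)cc1)C(F)(F)F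
F8 | step 9 | methyl (2E,3E,5S)-8-diazo-2-{[(4-methoxybenzyl)oxy]methylidene}-5-methyl-7-oxooct-3-enoate | [N-]=[N+]=CC(=O)C[C@H](C)/C=C/C(C(=O)OC)=C\OCc1ccc(OC)cc1
F9 | step 9 | methyl (2E,3E,5S)-8-diazo-9-hydroxy-2-{[(4-methoxybenzyl)oxy]methylidene}-5,9-dimethyl-7-oxodec-3-enoate | CC(C)(O)C(=[N+]=[N-])C(=O)C[C@H](C)/C=C/C(C(=O)OC)=C\OCc1ccc(OC)cc1
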